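**Retrosynthetic overview**
1. Locants: phthalide C1–C7a; spiroketal O1, C2 (hexyl), C3, C4, C5 (spiro), O6, C7 (methyl), C8, C9; ring A = O1/C2/C3/C4/C5, ring B = C5/O6/C7/C8/C9. The last disconnection cuts both C5–O bonds and leads to an open-chain alkynediol (alkyne C5≡C9, carbinols C2 and C7) that already carries the finished phthalide.
2. Enabling feature: C5 is a ketone-level carbon lying 1,4 to both carbinol oxygens (O1 through C2–C3–C4, O6 through C7–C8–C9). An alkyne C5≡C9 is therefore a neutral ketone surrogate whose inner carbon C5 is the only one that O1 (5-exo-dig, ring A) and then O6 (capture of the oxocarbenium ion, ring B, closed last) can reach through five-membered closures.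
3. Phthalide (closed before the spiroketal): lactone carbon C1 from CO2 after bromine–lithium exchange ortho to the (S)-benzylic alcohol; C3 by asymmetric transfer hydrogenation of an aryl ketone; ketone by iron-catalysed acylation of the chain Grignard reagent with 3,5-dimethoxybenzoyl chloride.
4. Chain from the chiral pool by two epoxide openings: (S)-epichlorohydrin (C2, extended by 1-bromo-5-chloropentane), 1-(trimethylsilyl)propyne as propargyl linchpin (C4, C5, C9), (S)-propylene oxide (C8, C7, methyl).
5. Order of ring formation: arene bought; lactone ring in step 8; ring A and then ring B in the cascade of step 10.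

Key step: step 10

Remark: 2,7-dialkyl-1,6-dioxaspiro[4.4]nonanes are assumed to have no useful thermodynamic preference at the spiro carbon, so step 10 is planned with chromatographic separation of the two spiro epimers and recycling of the unwanted one by re-equilibration.

**Step 1**
Reactants: 1 (S)-epichlorohydrin; 2 1-bromo-5-chloropentane
Product: 5 (2S)-2-(6-chlorohexyl)oxirane, via 5-chloropentylmagnesium bromide 3 (not isolated), via (2S)-1,8-dichlorooctan-2-ol 4 (not isolated)
Conditions: 2, Mg, THF, 30 °C; then 1, CuI (10 mol %), THF, −40 → −20 °C; aq. work-up; then NaOH (powdered), Et2O, rt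
Reagents that add atoms: none
Why: Copper-catalysed Grignard opening of the epoxide of 1 at its unsubstituted carbon followed by intramolecular Williamson closure of chlorohydrin 4 is the standard chiral-pool route to terminal epoxides; the C–O bond at the stereocentre is never broken, so the S configuration of 1 becomes C2 of the spiroketal.

**Step 2**
Reactants: 5 (2S)-2-(6-chlorohexyl)oxirane; 6 1-(trimethylsilyl)propyne
Product: 9 (5S)-11-chloroundec-1-yn-5-ol, via 3-lithio-1-(trimethylsilyl)propyne 7 (not isolated), via (5S)-11-chloro-1-(trimethylsilyl)undec-1-yn-5-ol 8 (not isolated)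
Conditions: 6, n-BuLi, THF, −78 → −20 °C; −78 °C, 5, then BF3·OEt2; aq. work-up; then K2CO3 (cat.), MeOH, rt
Reagents that add atoms: none
Why: SN2 opening of the terminal epoxide at its CH2 group by the silyl-stabilised propargyllithium 7 under BF3 activation (the silyl group suppresses allenyl products), followed by base-catalysed methanolysis of the alkynylsilane, gives the 4-alkyn-1-ol pattern needed for the later 5-exo-dig closure while the carbinol centre and the primary chloride stay untouched.

**Step 3**
Reactants: 9 (5S)-11-chloroundec-1-yn-5-ol; 10 (S)-propylene oxide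
Product: 12 (2S,8S)-14-chlorotetradec-4-yne-2,8-diol, via dilithio alkoxide–acetylide 11 (not isolated)
Conditions: n-BuLi (2.1 equiv), THF, −78 °C; BF3·OEt2 (2.5 equiv), then 10 (2 equiv), −78 °C
Reagents that add atoms: none
Why: Yamaguchi–Hirao alkynylation, in which the alkynyl trifluoroborate formed from dianion 11 and BF3·OEt2 opens 10 at its CH2 group at −78 °C, installs the second carbinol centre directly from the chiral pool (no bond to the stereocentre of 10 is broken) and leaves the primary chloride intact.

**Step 4**
Reactants: 12 (2S,8S)-14-chlorotetradec-4-yne-2,8-diol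
Product: 13 (2S,8S)-2,8-bis[(tert-butyldimethylsilyl)oxy]-14-chlorotetradec-4-yne
Conditions: TBSCl (2.5 equiv), imidazole, DMF, rt
Reagents that add atoms: tert-butyldimethylsilyl chloride (TBSCl), CC(C)(C)[Si](C)(C)Cl
Why: Routine silyl ether formation masks both secondary alcohols so that a Grignard reagent can be generated at the chloride terminus in the next step.

**Step 5**
Reactants: 13 (2S,8S)-2,8-bis[(tert-butyldimethylsilyl)oxy]-14-chlorotetradec-4-yne; 14 3,5-dimethoxybenzoyl chloride
Product: 16 (8S,14S)-8,14-bis[(tert-butyldimethylsilyl)oxy]-1-(3,5-dimethoxyphenyl)pentadec-11-yn-1-one, via alkylmagnesium chloride 15 (not isolated)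
Conditions: 13, Mg (activated by BrCH2CH2Br), THF, reflux; then 14, Fe(acac)3 (3 mol %), THF, −78 °C
Reagents that add atoms: none
Why: Iron-catalysed cross-coupling of an alkyl Grignard reagent with an aroyl chloride (Grignard acylation) is faster at −78 °C than addition to the ketone formed, so the reaction should stop at 16 and leave the internal alkyne and the silyl ethers untouched.

**Step 6**
Reactants: 16 (8S,14S)-8,14-bis[(tert-butyldimethylsilyl)oxy]-1-(3,5-dimethoxyphenyl)pentadec-11-yn-1-one
Product: 17 (1S,8S,14S)-8,14-bis[(tert-butyldimethylsilyl)oxy]-1-(3,5-dimethoxyphenyl)pentadec-11-yn-1-ol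
Conditions: RuCl(p-cymene)[(S,S)-TsDPEN] (1 mol %), HCO2H/Et3N azeotrope, 30 °C
Reagents that add atoms: none
Why: Noyori asymmetric transfer hydrogenation of an aryl alkyl ketone; the (S,S)-TsDPEN ruthenium hydride transfers hydride through its six-membered transition state with the aryl group held by a CH/π contact to the p-cymene ligand, which should set the benzylic centre as S (the future C3 of the phthalide) under catalyst control, the alkyne being inert.

**Step 7**
Reactants: 17 (1S,8S,14S)-8,14-bis[(tert-butyldimethylsilyl)oxy]-1-(3,5-dimethoxyphenyl)pentadec-11-yn-1-ol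
Product: 18 (1S,8S,14S)-1-(2-bromo-3,5-dimethoxyphenyl)-8,14-bis[(tert-butyldimethylsilyl)oxy]pentadec-11-yn-1-ol
Conditions: NBS (1.05 equiv), MeCN, 0 °C
Reagents that add atoms: N-bromosuccinimide (NBS), O=C1CCC(=O)N1Br
Why: Electrophilic aromatic bromination by NBS goes to the ring position next to the carbinol side chain, which is para to one methoxy group and ortho to the other and less hindered than the carbon between the two methoxy groups; the alkyne, the silyl ethers and the stereocentres are not affected at 0 °C.

**Step 8**
Reactants: 18 (1S,8S,14S)-1-(2-bromo-3,5-dimethoxyphenyl)-8,14-bis[(tert-butyldimethylsilyl)oxy]pentadec-11-yn-1-ol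
Product: 21 (3S)-3-[(7S,13S)-7,13-bis[(tert-butyldimethylsilyl)oxy]tetradec-10-yn-1-yl]-5,7-dimethoxy-2-benzofuran-1(3H)-one, via aryllithium lithium alkoxide 19 (not isolated), via ortho-(hydroxyalkyl)benzoic acid 20 (not isolated)
Conditions: n-BuLi (2.2 equiv), THF, −78 °C; CO2 (g), −78 °C → rt; then 1 M HCl, 0 °C → rt
Reagents that add atoms: carbon dioxide, O=C=O
Why: Bromine–lithium exchange on the lithium alkoxide, carboxylation of aryllithium 19 by CO2 and acid-induced lactonisation of hydroxy acid 20 (5-exo-trig acyl substitution) form the phthalide ring, the classical route from ortho-bromobenzylic alcohols; the benzylic C–O bond is not broken, so C3 stays S.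

**Step 9**
Reactants: 21 (3S)-3-[(7S,13S)-7,13-bis[(tert-butyldimethylsilyl)oxy]tetradec-10-yn-1-yl]-5,7-dimethoxy-2-benzofuran-1(3H)-one
Product: 22 (3S)-3-[(7S,13S)-7,13-dihydroxytetradec-10-yn-1-yl]-5,7-dimethoxy-2-benzofuran-1(3H)-one
Conditions: HF·pyridine, pyridine, THF, 0 °C → rt
Reagents that add atoms: none
Why: Fluoride-mediated cleavage of the two silyl ethers by buffered HF·pyridine frees the diol without opening the lactone or touching the alkyne, and any silyl ether already lost in the acidic work-up of step 8 converges on the same product.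

**Step 10**
Reactants: 22 (3S)-3-[(7S,13S)-7,13-dihydroxytetradec-10-yn-1-yl]-5,7-dimethoxy-2-benzofuran-1(3H)-one
Product: 24 (3S)-5,7-dimethoxy-3-{6-[(2S,5S,7S)-7-methyl-1,6-dioxaspiro[4.4]nonan-2-yl]hexyl}-2-benzofuran-1(3H)-one, via (Z)-enol ether 23 (not isolated)
Conditions: Ph3PAuCl (5 mol %), AgOTf (5 mol %), PPTS (10 mol %), CH2Cl2, rt; chromatography on base-washed silica
Reagents that add atoms: none
Why: Cationic monovalent gold (Ph3PAuOTf formed from Ph3PAuCl and AgOTf) activates the side-chain alkyne C10≡C11 (C5≡C9 of the spiroketal); the C7 hydroxyl adds anti to C10 in a 5-exo-dig oxyauration and protodeauration gives (Z)-enol ether 23 with ring A closed, after which protonation of 23 at C11 by PPTS gives a ring A oxocarbenium ion that the C13 hydroxyl captures in a 5-exo-trig closure, so that ring B and the spiro carbon are formed last. The closest known reaction type is the gold- or palladium-catalysed cycloisomerisation (double hydroalkoxylation) of alkynediols to spiroketals. The selectivity needed is regioselectivity for C10, and the position of the alkyne secures it: C10 is reached by both hydroxyls through five-membered transition states, whereas attack at C11 would need a 6-endo-dig closure by the C7 hydroxyl or a four-membered ring for the C13 hydroxyl; the 5-exo-dig mode of the C7 hydroxyl is also expected to outrun the 5-endo-dig mode open to the C13 hydroxyl, and lactone and arene are spectators. The carbinol centres C2 and C7 of the spiroketal come unchanged from 22. The spiro carbon C5 is the only new stereocentre; it is formed through the reversible oxocarbenium ion and is therefore under thermodynamic control, for which no strong bias is expected, so that the (5S) compound 24 should form together with its (5R) epimer, is separated by chromatography, and the epimer is returned to the PPTS conditions for re-equilibration.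

**Compound list**
1 | (S)-epichlorohydrin | ClC[C@@H]1CO1 | starting material
2 | 1-bromo-5-chloropentane | ClCCCCCBr | starting material
3 | 5-chloropentylmagnesium bromide | ClCCCCC[Mg]Br | intermediate
4 | (2S)-1,8-dichlorooctan-2-ol | ClC[C@@H](O)CCCCCCCl | intermediate
5 | (2S)-2-(6-chlorohexyl)oxirane | ClCCCCCC[C@H]1CO1 | intermediate
6 | 1-(trimethylsilyl)propyne | CC#C[Si](C)(C)C | starting material
7 | 3-lithio-1-(trimethylsilyl)propyne | [Li]CC#C[Si](C)(C)C | intermediate
8 | (5S)-11-chloro-1-(trimethylsilyl)undec-1-yn-5-ol | C[Si](C)(C)C#CCC[C@@H](O)CCCCCCCl | intermediate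
9 | (5S)-11-chloroundec-1-yn-5-ol | C#CCC[C@@H](O)CCCCCCCl | intermediate
10 | (S)-propylene oxide | C[C@H]1CO1 | starting material
11 | dilithium salt of 9 (lithium alkoxide and lithium acetylide) | [Li]C#CCC[C@@H](O[Li])CCCCCCCl | intermediate
12 | (2S,8S)-14-chlorotetradec-4-yne-2,8-diol | C[C@H](O)CC#CCC[C@@H](O)CCCCCCCl | intermediate
13 | (2S,8S)-2,8-bis[(tert-butyldimethylsilyl)oxy]-14-chlorotetradec-4-yne | C[C@H](O[Si](C)(C)C(C)(C)C)CC#CCC[C@@H](O[Si](C)(C)C(C)(C)C)CCCCCCCl | intermediate
14 | 3,5-dimethoxybenzoyl chloride | COc1cc(OC)cc(c1)C(Cl)=O | starting material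
15 | [(7S,13S)-7,13-bis[(tert-butyldimethylsilyl)oxy]tetradec-10-yn-1-yl]magnesium chloride | C[C@H](O[Si](C)(C)C(C)(C)C)CC#CCC[C@@H](O[Si](C)(C)C(C)(C)C)CCCCCC[Mg]Cl | intermediate
16 | (8S,14S)-8,14-bis[(tert-butyldimethylsilyl)oxy]-1-(3,5-dimethoxyphenyl)pentadec-11-yn-1-one | COc1cc(OC)cc(c1)C(=O)CCCCCC[C@H](O[Si](C)(C)C(C)(C)C)CCC#CC[C@H](C)O[Si](C)(C)C(C)(C)C | intermediate
17 | (1S,8S,14S)-8,14-bis[(tert-butyldimethylsilyl)oxy]-1-(3,5-dimethoxyphenyl)pentadec-11-yn-1-ol | COc1cc(OC)cc(c1)[C@@H](O)CCCCCC[C@H](O[Si](C)(C)C(C)(C)C)CCC#CC[C@H](C)O[Si](C)(C)C(C)(C)C | intermediate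
18 | (1S,8S,14S)-1-(2-bromo-3,5-dimethoxyphenyl)-8,14-bis[(tert-butyldimethylsilyl)oxy]pentadec-11-yn-1-ol | COc1cc(OC)c(Br)c(c1)[C@@H](O)CCCCCC[C@H](O[Si](C)(C)C(C)(C)C)CCC#CC[C@H](C)O[Si](C)(C)C(C)(C)C | intermediate
19 | lithium (1S,8S,14S)-8,14-bis[(tert-butyldimethylsilyl)oxy]-1-(2-lithio-3,5-dimethoxyphenyl)pentadec-11-yn-1-olate | COc1cc(OC)c([Li])c(c1)[C@@H](O[Li])CCCCCC[C@H](O[Si](C)(C)C(C)(C)C)CCC#CC[C@H](C)O[Si](C)(C)C(C)(C)C | intermediate
20 | 2-[(1S,8S,14S)-8,14-bis[(tert-butyldimethylsilyl)oxy]-1-hydroxypentadec-11-yn-1-yl]-4,6-dimethoxybenzoic acid | COc1cc(OC)c(C(O)=O)c(c1)[C@@H](O)CCCCCC[C@H](O[Si](C)(C)C(C)(C)C)CCC#CC[C@H](C)O[Si](C)(C)C(C)(C)C | intermediate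
21 | (3S)-3-[(7S,13S)-7,13-bis[(tert-butyldimethylsilyl)oxy]tetradec-10-yn-1-yl]-5,7-dimethoxy-2-benzofuran-1(3H)-one | COc1cc(OC)c2c(c1)[C@H](CCCCCC[C@H](O[Si](C)(C)C(C)(C)C)CCC#CC[C@H](C)O[Si](C)(C)C(C)(C)C)OC2=O | intermediate
22 | (3S)-3-[(7S,13S)-7,13-dihydroxytetradec-10-yn-1-yl]-5,7-dimethoxy-2-benzofuran-1(3H)-one | COc1cc(OC)c2c(c1)[C@H](CCCCCC[C@H](O)CCC#CC[C@H](C)O)OC2=O | intermediate
23 | (3S)-3-{6-[(2S,5Z)-5-[(3S)-3-hydroxybutylidene]oxolan-2-yl]hexyl}-5,7-dimethoxy-2-benzofuran-1(3H)-one | COc1cc(OC)c2c(c1)[C@H](CCCCCC[C@H]1CC/C(=C/C[C@H](C)O)/O1)OC2=O | intermediate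
24 | (3S)-5,7-dimethoxy-3-{6-[(2S,5S,7S)-7-methyl-1,6-dioxaspiro[4.4]nonan-2-yl]hexyl}-2-benzofuran-1(3H)-one | COc1cc(OC)c2c(c1)[C@H](CCCCCC[C@H]1CC[C@]3(CC[C@H](C)O3)O1)OC2=O | target

**Totals and risks**
Total step count: 10. Longest linear sequence: 10 steps (1 to 24); compounds 6, 10 and 14 enter as bought.

Step 10. The process at risk is the closure of ring B without any facial bias: the spiro carbon equilibrates through the oxocarbenium ion, so both spiro epimers form and may be hard to separate. A lesser risk is a competing 6-endo-dig closure. The fallback replaces thermodynamic control by catalyst-controlled kinetic closure in two operations. Setting out from 22, the gold step is run base-buffered (AuCl 5 mol %, K2CO3 10 mol %, MeCN, rt) so that it stops at enol ether 23, which is filtered through basic alumina and not chromatographed. Compound 23 is then closed at low temperature by a confined BINOL-derived imidodiphosphoric acid (5 mol %, MTBE, −35 °C), the catalytic asymmetric spiroacetalisation of hydroxy enol ethers; both enantiomers of the acid are screened for the one that is matched with the (5S) configuration, and the route is rejoined at 24. Whatever still forms of the epimer (3S)-5,7-dimethoxy-3-{6-[(2S,5R,7S)-7-methyl-1,6-dioxaspiro[4.4]nonan-2-yl]hexyl}-2-benzofuran-1(3H)-one F1 is removed by chromatography and returned to 24 by re-equilibration with PPTS.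

Step 3. The lithium alkoxide of dianion 11 may sequester BF3 and aggregate, so that the alkynyl borate forms incompletely and the epoxide opening stalls. The fallback protects before alkynylation. Setting out from 9, silylation (TBSCl, imidazole, DMF) should give (5S)-5-[(tert-butyldimethylsilyl)oxy]-11-chloroundec-1-yne F2. Deprotonation (n-BuLi, THF, −78 °C) gives its lithium acetylide F3, which opens 10 under BF3·OEt2 to (2S,8S)-8-[(tert-butyldimethylsilyl)oxy]-14-chlorotetradec-4-yn-2-ol F4. Silylation of the remaining alcohol under the conditions of step 4 rejoins the route at 13.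

Step 8. Aryllithium 19 may be quenched by proton transfer from the propargylic C–H bonds or alkylated by the 1-bromobutane released in the exchange, and the acidic lactonisation may start to cleave the silyl ethers. The fallback replaces the organolithium sequence by a palladium-catalysed carbonylative lactonisation. Setting out from 18, the conditions are Pd(OAc)2 (5 mol %), Xantphos, CO (1 atm), Et3N, toluene, 90 °C. Oxidative addition of zerovalent palladium into the C–Br bond, CO insertion and capture of the acylpalladium by the neighbouring benzylic hydroxyl should give 21 directly, where the route is rejoined; no compound outside the list is made (F0).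

**Further compounds**
F1 | step 10 | (3S)-5,7-dimethoxy-3-{6-[(2S,5R,7S)-7-methyl-1,6-dioxaspiro[4.4]nonan-2-yl]hexyl}-2-benzofuran-1(3H)-one | COc1cc(OC)c2c(c1)[C@H](CCCCCC[C@H]1CC[C@@]3(CC[C@H](C)O3)O1)OC2=O
F2 | step 3 | (5S)-5-[(tert-butyldimethylsilyl)oxy]-11-chloroundec-1-yne | C#CCC[C@@H](O[Si](C)(C)C(C)(C)C)CCCCCCCl
F3 | step 3 | lithium acetylide of F2 | [Li]C#CCC[C@@H](O[Si](C)(C)C(C)(C)C)CCCCCCCl
F4 | step 3 | (2S,8S)-8-[(tert-butyldimethylsilyl)oxy]-14-chlorotetradec-4-yn-2-ol | C[C@H](O)CC#CCC[C@@H](O[Si](C)(C)C(C)(C)C)CCCCCCCl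
F0 | step 8 | none | none
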